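**Retrosynthetic overview**
1. The interflavan bond C4(upper)–C6(lower) is cut last: a C4 cation of the upper unit (stabilised by O7 para and O1 ortho to C4a) is joined to the benzylated lower flavan by Friedel–Crafts alkylation. Both partners come from one flavan-4-ol, so the two (2S,3S) units share every step up to it.
2. That flavan-4-ol comes from a 2,3-cis 3-benzyloxyflavanone. Its ring C is closed in one pot from an α-benzyloxy 2-fluoroaryl ketone (ring A) and 3,4-bis(benzyloxy)benzaldehyde (ring B): C2–C3 by a diisopinocampheylboron syn-aldol, O1–C8a by fluoride-triggered SNAr.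
3. Enabling feature: C4 of ring C sits on C4a, the ring A carbon ortho to C8a. As a ketone this one carbon acidifies C3–H (enolate for C2–C3) and activates the C8a–F bond (SNAr for O1–C8a); after reduction it is the 2,4-dioxygenated benzylic position that ionises for the interflavan bond.
4. Ring order: rings A and B are bought as arenes; ring C of both units is formed in step 3; eight benzyl ethers are removed at the end.

Key step: step 3

Assumption: (+)-Ipc2BOTf, the reagent made from (−)-α-pinene, is taken to direct the (Z)-enol borinate to the Re face of the aldehyde; if the sense proves opposite, the reagent from (+)-α-pinene is used and the route is otherwise unchanged.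

**Step 1**
Reactants: 1 4-bromo-3-fluorophenol
Product: 2 4-(benzyloxy)-1-bromo-2-fluorobenzene
Conditions: BnBr, K2CO3, DMF, rt
Reagents that add atoms: benzyl bromide, BrCc1ccccc1
Why: Williamson ether synthesis, in which the phenoxide formed with K2CO3 displaces bromide from benzyl bromide by SN2; no stereocenter is involved.

**Step 2**
Reactants: 2 4-(benzyloxy)-1-bromo-2-fluorobenzene; 3 2-(benzyloxy)-N-methoxy-N-methylacetamide
Product: 6 2-(benzyloxy)-1-[4-(benzyloxy)-2-fluorophenyl]ethan-1-one, via [4-(benzyloxy)-2-fluorophenyl]lithium 4 (not isolated), via lithium hemiaminal adduct 5 (not isolated)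
Conditions: n-BuLi, THF, −78 °C; then 3, −78 °C; aq NH4Cl
Reagents that add atoms: none
Why: Weinreb ketone synthesis, in which lithium–bromine exchange at −78 °C should be faster than ortho-deprotonation or LiF loss from 4, and the chelated adduct 5 should hold until the quench so that no over-addition occurs; no stereocenter is formed.

**Step 3**
Reactants: 6 2-(benzyloxy)-1-[4-(benzyloxy)-2-fluorophenyl]ethan-1-one; 7 3,4-bis(benzyloxy)benzaldehyde
Product: 11 (2S,3R)-3,7-bis(benzyloxy)-2-[3,4-bis(benzyloxy)phenyl]chroman-4-one (2,3-cis), via (Z)-enol diisopinocampheylborinate 8 (not isolated), via syn boron aldolate 9 (not isolated), via fluoroborate ate complex 10 (not isolated)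
Conditions: (+)-Ipc2BOTf (freshly prepared, 1.3 equiv), i-Pr2NEt (1.5 equiv), CH2Cl2, −78 °C; 7 (1.2 equiv), −78 to −25 °C; then (Me2N)3S+ Me3SiF2− (TASF, 3 equiv), THF, −78 to −30 °C; AcOH, pH 7 buffer
Reagents that add atoms: none
Why: Proposed new method: soft enolisation of 6 with (+)-Ipc2BOTf and i-Pr2NEt should give the (Z)-enol borinate 8 (benzyloxy and boryloxy groups cis), which adds to aldehyde 7 through a closed Zimmerman–Traxler chair and forms the C2–C3 bond as syn boron aldolate 9; fluoride then binds to boron, as in the conversion of boron esters into fluoroborates, and the C2 oxygen of ate complex 10 attacks C8a, ortho to the C4 carbonyl, through a Meisenheimer adduct and expels fluoride (SNAr), the strong B–F bonds of the borate by-product providing the driving force. The closest known reaction types are the boron-mediated syn-aldol of (Z)-enol diisopinocampheylborinates and the enolate C-acylation/SNAr annulation of 2-fluoroaryl ketones to chromones; their merger on an α-alkoxy ketone with retention of the aldol stereochemistry is the untested part. Ring C is closed in the 6-exo-trig mode by the C2 oxygen, the only nucleophile that can reach C8a through a six-membered transition state. C3 is controlled by the (Z)-enolate geometry (syn aldol, which becomes 2,3-cis because the C2–O bond is retained in the ring closure), and C2 by the isopinocampheyl ligands, taken to direct the enolate to the Re face of 7. The step needs ring closure to outrun retro-aldol cleavage and C3 epimerisation; the ortho-acyl activation of the C8a–F bond, the low temperature (which favours the cyclisation, with its low activation enthalpy, over the fragmentation), the weakly basic fluoride trigger and the pseudo-equatorial C3–H of the cis product, which is poorly aligned for enolisation, are meant to secure this.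

**Step 4**
Reactants: 11 (2S,3R)-3,7-bis(benzyloxy)-2-[3,4-bis(benzyloxy)phenyl]chroman-4-one
Product: 12 (2S,3S,4S)-3,7-bis(benzyloxy)-2-[3,4-bis(benzyloxy)phenyl]chroman-4-ol (2,3-cis-3,4-cis)
Conditions: NaBH4, CeCl3·7H2O, MeOH/THF, −40 °C
Reagents that add atoms: none
Why: Luche reduction, in which cerium-activated 1,2-hydride addition at −40 °C should be faster than base-mediated epimerisation at C3, and hydride is expected to enter C4 axially, anti to the pseudo-axial 3-benzyloxy group, which sets C4 as the 3,4-cis alcohol (this centre is planarised again in steps 5 and 6, so its C4 epimer would serve equally).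

**Step 5**
Reactants: 12 (2S,3S,4S)-3,7-bis(benzyloxy)-2-[3,4-bis(benzyloxy)phenyl]chroman-4-ol (about three quarters of the batch)
Product: 13 (2S,3S)-3,7-bis(benzyloxy)-2-[3,4-bis(benzyloxy)phenyl]chromane (tetra-O-benzyl ent-epifisetinidol)
Conditions: Et3SiH (5 equiv), CF3CO2H (3 equiv), CH2Cl2, −40 to 0 °C, slow addition of 12
Reagents that add atoms: none
Why: Ionic hydrogenation, in which CF3CO2H ionises the 4-hydroxyl to the benzylic cation stabilised by O7 (para) and O1 (ortho) and excess Et3SiH reduces it to the methylene group without touching C2 or C3.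

**Step 6**
Reactants: 12 (2S,3S,4S)-3,7-bis(benzyloxy)-2-[3,4-bis(benzyloxy)phenyl]chroman-4-ol; 13 (2S,3S)-3,7-bis(benzyloxy)-2-[3,4-bis(benzyloxy)phenyl]chromane
Product: 14 octa-O-benzyl ether of the target (upper unit 2,3-cis-3,4-trans, C4 bonded to C6 of the lower 2,3-cis unit; configurations as in 15)
Conditions: 13 (3 equiv), Me3SiOTf (0.2 equiv), 4 Å MS, CH2Cl2, −78 to −40 °C, slow addition of 12
Reagents that add atoms: none
Why: Friedel–Crafts alkylation (interflavan coupling), in which Me3SiOTf ionises 12 to the same C4 cation, the dioxygenated ring A of 13 attacks through C6 (para to O1 and ortho to O7, whereas C8 is flanked by two oxygen substituents), and the new C4 stereocenter is set by substrate control, the nucleophile entering anti to the pseudo-axial 3-benzyloxy group and to the 2-aryl group to give the 3,4-trans linkage.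

**Step 7**
Reactants: 14 octa-O-benzyl ether of the target
Product: 15 (2S,3S,4R)-2-(3,4-dihydroxyphenyl)-4-[(2S,3S)-2-(3,4-dihydroxyphenyl)-3,7-dihydroxychroman-6-yl]chromane-3,7-diol (ent-epifisetinidol-(4α→6)-ent-epifisetinidol)
Conditions: H2 (1 atm), Pd(OH)2/C, THF/MeOH/H2O, rt
Reagents that add atoms: none
Why: Hydrogenolysis, in which Pd(OH)2/C under H2 cleaves the eight O-benzyl bonds while the C2–O1 bonds and the doubly benzylic C4–C6 bond should survive the neutral conditions, so all five stereocenters are carried through unchanged.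

**Compound list**
1 | 4-bromo-3-fluorophenol | Oc1ccc(Br)c(F)c1 | starting material
2 | 4-(benzyloxy)-1-bromo-2-fluorobenzene | Fc1cc(OCc2ccccc2)ccc1Br | intermediate
3 | 2-(benzyloxy)-N-methoxy-N-methylacetamide | CON(C)C(=O)COCc1ccccc1 | starting material
4 | [4-(benzyloxy)-2-fluorophenyl]lithium | [Li]c1ccc(OCc2ccccc2)cc1F | intermediate
5 | lithium 2-(benzyloxy)-1-[4-(benzyloxy)-2-fluorophenyl]-1-[methoxy(methyl)amino]ethan-1-olate (hemiaminal adduct) | [Li]OC(COCc1ccccc1)(N(C)OC)c1ccc(OCc2ccccc2)cc1F | intermediate
6 | 2-(benzyloxy)-1-[4-(benzyloxy)-2-fluorophenyl]ethan-1-one | O=C(COCc1ccccc1)c1ccc(OCc2ccccc2)cc1F | intermediate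
7 | 3,4-bis(benzyloxy)benzaldehyde | O=Cc1ccc(OCc2ccccc2)c(OCc2ccccc2)c1 | starting material
8 | (Z)-2-(benzyloxy)-1-[4-(benzyloxy)-2-fluorophenyl]ethenyl diisopinocampheylborinate (benzyloxy cis to boryloxy; isopinocampheyl groups from (−)-α-pinene) | Fc1cc(OCc2ccccc2)ccc1/C(=C/OCc1ccccc1)OB([C@H]1C[C@H]2C[C@@H]([C@@H]1C)C2(C)C)[C@H]1C[C@H]2C[C@@H]([C@@H]1C)C2(C)C | intermediate
9 | (1S,2R)-2-(benzyloxy)-3-[4-(benzyloxy)-2-fluorophenyl]-1-[3,4-bis(benzyloxy)phenyl]-3-oxopropyl diisopinocampheylborinate (syn boron aldolate) | B([C@H]1C[C@H]2C[C@@H]([C@@H]1C)C2(C)C)([C@H]1C[C@H]2C[C@@H]([C@@H]1C)C2(C)C)O[C@@H](c1ccc(OCc2ccccc2)c(OCc2ccccc2)c1)[C@@H](OCc1ccccc1)C(=O)c1ccc(OCc2ccccc2)cc1F | intermediate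
10 | tris(dimethylamino)sulfonium salt of the B-fluoro ate complex of 9 (configuration as in 9) | CN(C)[S+](N(C)C)N(C)C.F[B-]([C@H]1C[C@H]2C[C@@H]([C@@H]1C)C2(C)C)([C@H]1C[C@H]2C[C@@H]([C@@H]1C)C2(C)C)O[C@@H](c1ccc(OCc2ccccc2)c(OCc2ccccc2)c1)[C@@H](OCc1ccccc1)C(=O)c1ccc(OCc2ccccc2)cc1F | intermediate
11 | (2S,3R)-3,7-bis(benzyloxy)-2-[3,4-bis(benzyloxy)phenyl]chroman-4-one (2,3-cis) | O=C1c2ccc(OCc3ccccc3)cc2O[C@@H](c2ccc(OCc3ccccc3)c(OCc3ccccc3)c2)[C@H]1OCc1ccccc1 | intermediate
12 | (2S,3S,4S)-3,7-bis(benzyloxy)-2-[3,4-bis(benzyloxy)phenyl]chroman-4-ol (2,3-cis-3,4-cis) | c1ccccc1COc1ccc2c(c1)O[C@@H](c1ccc(OCc3ccccc3)c(OCc3ccccc3)c1)[C@@H](OCc1ccccc1)[C@H]2O | intermediate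
13 | (2S,3S)-3,7-bis(benzyloxy)-2-[3,4-bis(benzyloxy)phenyl]chromane (2,3-cis) | c1ccccc1COc1ccc2c(c1)O[C@@H](c1ccc(OCc3ccccc3)c(OCc3ccccc3)c1)[C@@H](OCc1ccccc1)C2 | intermediate
14 | octa-O-benzyl ether of 15 (every hydroxyl benzylated; configurations as in 15) | c1ccccc1COc1ccc2c(c1)O[C@@H](c1ccc(OCc3ccccc3)c(OCc3ccccc3)c1)[C@@H](OCc1ccccc1)[C@@H]2c1cc2c(cc1OCc1ccccc1)O[C@@H](c1ccc(OCc3ccccc3)c(OCc3ccccc3)c1)[C@@H](OCc1ccccc1)C2 | intermediate
15 | (2S,3S,4R)-2-(3,4-dihydroxyphenyl)-4-[(2S,3S)-2-(3,4-dihydroxyphenyl)-3,7-dihydroxychroman-6-yl]chromane-3,7-diol | Oc1ccc2c(c1)O[C@@H](c1ccc(O)c(O)c1)[C@@H](O)[C@@H]2c1cc2c(cc1O)O[C@@H](c1ccc(O)c(O)c1)[C@@H](O)C2 | target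

**Step count and risks**
Total steps: 7. Longest linear sequence: 7 steps (13 is made from 12, so there is no separate branch).

Steps most likely to fail:

(a) Step 3 (proposed new method). Once fluoride frees the C2 oxygen from boron, retro-aldol fragmentation and base-mediated epimerisation at C3 may compete with ring closure and erode both the cis configuration and the enantiomeric purity. The facial selectivity of the isopinocampheyl ligands toward an aromatic aldehyde may also be incomplete. The fallback uses known reactions only and separates the two bond formations. Setting out from 6 and 7, the same boron aldol is stopped at aldolate 9 and worked up oxidatively (MeOH, pH 7 buffer, H2O2, 0 °C) to isolate the syn-aldol (2R,3S)-2-(benzyloxy)-1-[4-(benzyloxy)-2-fluorophenyl]-3-[3,4-bis(benzyloxy)phenyl]-3-hydroxypropan-1-one F1, whose enantiomeric purity can be checked and, if it crystallises, upgraded. Hydroxyl-directed anti reduction with Me4NBH(OAc)3 (Evans–Saksena reduction; MeCN/AcOH, −30 °C) should then give the anti-1,3-diol (1S,2R,3S)-2-(benzyloxy)-1-[4-(benzyloxy)-2-fluorophenyl]-3-[3,4-bis(benzyloxy)phenyl]propane-1,3-diol F2, in which neither retro-aldol cleavage nor C3 epimerisation is possible. KOt-Bu in THF/DMF at 60 °C then closes ring C by intramolecular SNAr of the alkoxide on the carbon bearing ring B onto the unactivated fluoroarene (the other alkoxide cannot reach C8a). This should give 12, where the route is rejoined.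

(b) Step 6. The electrophile and the product carry nucleophilic A rings of their own, so over-alkylation to oligomers may compete. Attack through C8 instead of C6 of 13 would give the regioisomeric linkage. The fallback moves the union to the free-phenol stage. Setting out from 11 and 13, hydrogenolysis of 11 (H2, Pd(OH)2/C, THF/MeOH) should give the free cis-dihydroflavonol (2S,3R)-2-(3,4-dihydroxyphenyl)-3,7-dihydroxychroman-4-one F3. NaBH4 in EtOH should reduce it to the flavan-3,4-diol (2S,3S,4S)-2-(3,4-dihydroxyphenyl)chromane-3,4,7-triol F4. Hydrogenolysis of 13 should give ent-epifisetinidol, (2S,3S)-2-(3,4-dihydroxyphenyl)chromane-3,7-diol F5. F4 and an excess of F5 are then condensed in 0.1 M aqueous-ethanolic HCl at rt, the classical flavan-3,4-diol/flavan-3-ol condensation, in which a resorcinol-type ring A reacts through C6 and a 2,3-cis cation is captured 3,4-trans. This should give 15 directly, where the route ends.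

(c) Step 5. The C4 cation may be captured by the A ring of another flavan molecule (self-condensation) or lose the C3 proton to a flav-3-ene faster than hydride is transferred from the silane. The fallback avoids the cation by a radical deoxygenation. Setting out from 12, 1,1'-thiocarbonyldiimidazole (DMAP, CH2Cl2, rt) should give the 4-O-(imidazol-1-ylthiocarbonyl) derivative of 12 (configuration as in 12) F6. Bu3SnH and AIBN in toluene at 80 °C (Barton–McCombie deoxygenation) should then give 13, where the route is rejoined.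

**Further compounds**
F1 | step 3 | (2R,3S)-2-(benzyloxy)-1-[4-(benzyloxy)-2-fluorophenyl]-3-[3,4-bis(benzyloxy)phenyl]-3-hydroxypropan-1-one | O[C@@H](c1ccc(OCc2ccccc2)c(OCc2ccccc2)c1)[C@@H](OCc1ccccc1)C(=O)c1ccc(OCc2ccccc2)cc1F
F2 | step 3 | (1S,2R,3S)-2-(benzyloxy)-1-[4-(benzyloxy)-2-fluorophenyl]-3-[3,4-bis(benzyloxy)phenyl]propane-1,3-diol | O[C@@H](c1ccc(OCc2ccccc2)c(OCc2ccccc2)c1)[C@@H](OCc1ccccc1)[C@@H](O)c1ccc(OCc2ccccc2)cc1F
F3 | step 6 | (2S,3R)-2-(3,4-dihydroxyphenyl)-3,7-dihydroxychroman-4-one (2,3-cis) | O=C1c2ccc(O)cc2O[C@@H](c2ccc(O)c(O)c2)[C@H]1O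
F4 | step 6 | (2S,3S,4S)-2-(3,4-dihydroxyphenyl)chromane-3,4,7-triol (2,3-cis-3,4-cis) | Oc1ccc2c(c1)O[C@@H](c1ccc(O)c(O)c1)[C@@H](O)[C@H]2O
F5 | step 6 | (2S,3S)-2-(3,4-dihydroxyphenyl)chromane-3,7-diol (ent-epifisetinidol) | Oc1ccc2c(c1)O[C@@H](c1ccc(O)c(O)c1)[C@@H](O)C2
F6 | step 5 | 4-O-(imidazol-1-ylthiocarbonyl) derivative of 12 (configuration as in 12) | c1ccccc1COc1ccc2c(c1)O[C@@H](c1ccc(OCc3ccccc3)c(OCc3ccccc3)c1)[C@@H](OCc1ccccc1)[C@H]2OC(=S)n1ccnc1
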